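**Plan**

- Retrosynthesis: after O-debenzylation, each lactone is cut at C2(=O)–C3 and at C3-CH2–aryl (four C–C bonds in all). This leaves dibromo diaryl ether 17 and two molecules of one chiral homoallylic oxalate 11. 17 is cut at the diaryl ether C–O bond (phenol 15 + boronic acid 16), and 11 at C4–CH2Ar (auxiliary alkylation).
- Enabling feature: in both lactones C3 and its exocyclic CH2 are the two carbons of a vinyl group on C4, O1–C2 is an alkoxycarbonyl radical, and the CH2 ends on C1 of ring A or ring B of the central diaryl ether. The two 4-(3,4-dimethoxybenzyl) lactone halves are identical, so one building block serves twice.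
- Forward: auxiliary alkylation, reduction and oxalate formation give 11. Benzylation, Baeyer–Villiger oxidation and Chan–Lam coupling give 17. One twofold alkoxycarbonyl radical cyclisation–arylation closes both lactones and joins the three fragments, and hydrogenolysis frees the phenol.
- Stereochemistry: both C4 centres (S) come from one purchased oxazolidinone stereocentre. Both C3 centres are relayed from C4 by substrate control in the key event (trans), backed by equilibration.

Key step: step 8

Assumption: both lactones are read as (3S,4S), i.e. trans, and are numbered O1, C2(=O), C3, C4, C5. Ring A is the 4-aryloxy-3-methoxyphenyl ring and ring B the ring that carries the free OH. Compounds 5, 12 and 16 are taken as purchasable.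

**Route**

Step 1
Reactants: 1 (S)-4-benzyloxazolidin-2-one; 2 (E)-but-2-enoyl chloride
Product: 4 (S)-4-benzyl-3-[(E)-but-2-enoyl]oxazolidin-2-one, via lithium oxazolidinide 3 (not isolated)
Conditions: n-BuLi (1.05 equiv), THF, −78 °C; then 2 (1.1 equiv), −78 to 0 °C
Reagents that add atoms: none
Why: N-acylation of the lithiated oxazolidinone by the acid chloride is the standard entry to enoyl imides and does not touch the auxiliary stereocentre.

Step 2
Reactants: 4 (S)-4-benzyl-3-[(E)-but-2-enoyl]oxazolidin-2-one; 5 4-(bromomethyl)-1,2-dimethoxybenzene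
Product: 7 (S)-4-benzyl-3-[(S)-2-(3,4-dimethoxybenzyl)but-3-enoyl]oxazolidin-2-one, via sodium dienolate 6 (not isolated)
Conditions: NaHMDS (1.1 equiv), THF, −78 °C; then 5 (1.5 equiv), −78 to −45 °C; AcOH quench at −78 °C
Reagents that add atoms: none
Why: Evans alkylation in its deconjugative form: γ-deprotonation gives the chelated (Z)-dienolate, which is benzylated at the α-carbon on the face away from the auxiliary benzyl group, setting the (S) centre that becomes C4 of both lactones.

Step 3
Reactants: 7 (S)-4-benzyl-3-[(S)-2-(3,4-dimethoxybenzyl)but-3-enoyl]oxazolidin-2-one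
Product: 8 (S)-2-(3,4-dimethoxybenzyl)but-3-en-1-ol
Conditions: LiBH4 (1.5 equiv), H2O (1.5 equiv), Et2O, 0 °C
Reagents that add atoms: none
Why: Reductive cleavage of the imide by the mildly basic borohydride should give the primary alcohol and return the auxiliary without moving the double bond into conjugation or epimerising the allylic centre.

Step 4
Reactants: 8 (S)-2-(3,4-dimethoxybenzyl)but-3-en-1-ol
Product: 11 cesium 2-{[(S)-2-(3,4-dimethoxybenzyl)but-3-en-1-yl]oxy}-2-oxoacetate, via chlorooxoacetate 9 (not isolated), via hydrogen oxalate 10 (not isolated)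
Conditions: (COCl)2 (2 equiv), Et2O, 0 °C to rt, evaporate; H2O, THF, 0 °C; CsHCO3 (1.0 equiv), H2O/MeCN, freeze-dry
Reagents that add atoms: oxalyl chloride ClC(=O)C(=O)Cl; water O; cesium hydrogen carbonate [Cs+].OC([O-])=O
Why: Standard half-oxalate formation: the primary alcohol is acylated by excess oxalyl chloride, the remaining acid chloride hydrolyses far faster than the ester, and the strongly acidic half-ester is neutralised by hydrogen carbonate without ester cleavage.

Step 5
Reactants: 12 5-bromo-2-hydroxy-3-methoxybenzaldehyde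
Product: 13 2-(benzyloxy)-5-bromo-3-methoxybenzaldehyde
Conditions: BnBr (1.2 equiv), K2CO3, DMF, 50 °C
Reagents that add atoms: benzyl bromide BrCc1ccccc1
Why: Williamson etherification of the acidic ortho-formyl phenol installs the benzyl ether that masks the future ring-B hydroxyl until the last step.

Step 6
Reactants: 13 2-(benzyloxy)-5-bromo-3-methoxybenzaldehyde
Product: 15 2-(benzyloxy)-5-bromo-3-methoxyphenol, via aryl formate 14 (not isolated)
Conditions: mCPBA (1.5 equiv), CH2Cl2, rt; then K2CO3 (cat.), MeOH, rt
Reagents that add atoms: mCPBA OOC(=O)c1cccc(Cl)c1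
Why: Baeyer–Villiger (Dakin-type) oxidation: the electron-rich ortho-alkoxy aryl group migrates in preference to hydride to give the aryl formate, which is methanolysed to the phenol that will carry the diaryl ether oxygen.

Step 7
Reactants: 15 2-(benzyloxy)-5-bromo-3-methoxyphenol; 16 (4-bromo-2-methoxyphenyl)boronic acid
Product: 17 2-(benzyloxy)-5-bromo-1-(4-bromo-2-methoxyphenoxy)-3-methoxybenzene
Conditions: 16 (2 equiv), Cu(OAc)2 (0.2 equiv), pyridine (3 equiv), 4 Å MS, CH2Cl2, O2 (1 atm), rt
Reagents that add atoms: none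
Why: Chan–Lam oxidative C–O coupling of a phenol with an arylboronic acid proceeds at room temperature, where both aryl bromides are inert to copper, so the two C–Br bonds needed for step 8 survive.

Step 8
Reactants: 17 2-(benzyloxy)-5-bromo-1-(4-bromo-2-methoxyphenoxy)-3-methoxybenzene; 11 cesium 2-{[(S)-2-(3,4-dimethoxybenzyl)but-3-en-1-yl]oxy}-2-oxoacetate
Product: 20 O-benzyl ether of the target (both lactones closed), via ring-A bromide monolactone 18 (not isolated), via ring-B bromide monolactone 19 (not isolated)
Conditions: 17 (1.0 equiv), 11 (3.0 equiv), Ir[dF(CF3)ppy]2(dtbbpy)PF6 (2 mol %), NiBr2·dme (20 mol %), 4,4'-di-tert-butyl-2,2'-bipyridine (24 mol %), degassed 1,4-dioxane/DMSO (5:1), blue LEDs, 35 °C; then crude product, DBU (0.5 equiv), PhMe, 80 °C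
Reagents that add atoms: none
Why: Proposed new method: the photoexcited trivalent iridium complex oxidises the carboxylate of 11, CO2 leaves, and the primary O-alkyl alkoxycarbonyl radical (slow to lose a second CO2, since only a primary alkyl radical would result) attacks the internal vinyl carbon to form the C2(=O)–C3 bond; the exocyclic C3–CH2 radical is then trapped by the aryl nickel bromide formed by oxidative addition of zerovalent nickel into a C–Br bond of 17, reductive elimination from trivalent nickel forms the CH2–aryl bond, and the sequence repeats at the second C–Br bond through 18 or 19. The closest known reaction type is the alkoxycarbonyl radical cyclisation–cross-coupling cascade of tertiary-alcohol-derived homoallylic oxalates with aryl bromides under iridium photoredox and nickel catalysis, backed by tin hydride cyclisations of primary homoallylic selenocarbonates; new here are the primary oxalate with an allylic stereocentre and the twofold use on one dibromide. Each γ-butyrolactone closes in the 5-exo-trig mode. Each new C3 stereocentre is controlled by the neighbouring C4 centre: in the chair-like transition state the 3,4-dimethoxybenzyl group sits pseudo-equatorial and the new C3–CH2 bond forms trans to it, giving (3S,4S), and the DBU stage converts any cis epimer into the more stable trans lactone through the lactone enolate, C3 being the only epimerisable centre. The step needs cyclisation to outrun direct nickel capture of the alkoxycarbonyl radical (which would give aryl esters) and needs coupling at both bromides; the first is secured by the unimolecular 5-exo rate onto a terminal alkene five atoms from the radical centre against a low nickel concentration, the second by the excess of 11 and the similar electron-rich character of the two C–Br bonds.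

Step 9
Reactants: 20 O-benzyl ether of the target
Product: 21 target bis-lactone (CNP0183104.1)
Conditions: H2 (1 atm), Pd/C (10 wt %), EtOAc/MeOH, rt
Reagents that add atoms: none
Why: Hydrogenolysis of the benzyl aryl ether frees the ring-B phenol; the lactones, the diaryl ether and the methyl ethers are inert, and no alkene or C–Br bond remains.

**Compound list**

1 | (S)-4-benzyloxazolidin-2-one | O=C1OC[C@H](Cc2ccccc2)N1 | starting material
2 | (E)-but-2-enoyl chloride (crotonyl chloride) | C/C=C/C(=O)Cl | starting material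
3 | lithium salt of 1 (N-lithio oxazolidinone, formed in the flask) | [Li+].O=C1OC[C@H](Cc2ccccc2)[N-]1 | intermediate
4 | (S)-4-benzyl-3-[(E)-but-2-enoyl]oxazolidin-2-one | C/C=C/C(=O)N1C(=O)OC[C@@H]1Cc1ccccc1 | intermediate
5 | 4-(bromomethyl)-1,2-dimethoxybenzene (3,4-dimethoxybenzyl bromide) | COc1ccc(CBr)cc1OC | starting material
6 | sodium (Z)-dienolate of 4 (formed in the flask) | [Na+].[O-]/C(=C\C=C)N1C(=O)OC[C@@H]1Cc1ccccc1 | intermediate
7 | (S)-4-benzyl-3-[(S)-2-(3,4-dimethoxybenzyl)but-3-enoyl]oxazolidin-2-one | COc1ccc(C[C@@H](C=C)C(=O)N2C(=O)OC[C@@H]2Cc2ccccc2)cc1OC | intermediate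
8 | (S)-2-(3,4-dimethoxybenzyl)but-3-en-1-ol | COc1ccc(C[C@@H](C=C)CO)cc1OC | intermediate
9 | (S)-2-(3,4-dimethoxybenzyl)but-3-en-1-yl 2-chloro-2-oxoacetate (formed in the flask) | COc1ccc(C[C@@H](C=C)COC(=O)C(Cl)=O)cc1OC | intermediate
10 | 2-{[(S)-2-(3,4-dimethoxybenzyl)but-3-en-1-yl]oxy}-2-oxoacetic acid (formed in the flask) | COc1ccc(C[C@@H](C=C)COC(=O)C(O)=O)cc1OC | intermediate
11 | cesium 2-{[(S)-2-(3,4-dimethoxybenzyl)but-3-en-1-yl]oxy}-2-oxoacetate | [Cs+].COc1ccc(C[C@@H](C=C)COC(=O)C([O-])=O)cc1OC | intermediate
12 | 5-bromo-2-hydroxy-3-methoxybenzaldehyde | COc1cc(Br)cc(C=O)c1O | starting material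
13 | 2-(benzyloxy)-5-bromo-3-methoxybenzaldehyde | COc1cc(Br)cc(C=O)c1OCc1ccccc1 | intermediate
14 | 2-(benzyloxy)-5-bromo-3-methoxyphenyl formate (formed in the flask) | COc1cc(Br)cc(OC=O)c1OCc1ccccc1 | intermediate
15 | 2-(benzyloxy)-5-bromo-3-methoxyphenol | COc1cc(Br)cc(O)c1OCc1ccccc1 | intermediate
16 | (4-bromo-2-methoxyphenyl)boronic acid | COc1cc(Br)ccc1B(O)O | starting material
17 | 2-(benzyloxy)-5-bromo-1-(4-bromo-2-methoxyphenoxy)-3-methoxybenzene | COc1cc(Br)ccc1Oc1cc(Br)cc(OC)c1OCc1ccccc1 | intermediate
18 | (3S,4S)-3-[4-(benzyloxy)-3-(4-bromo-2-methoxyphenoxy)-5-methoxybenzyl]-4-(3,4-dimethoxybenzyl)dihydrofuran-2(3H)-one (lactone B closed, bromide left on ring A; formed in the flask) | COc1cc(Br)ccc1Oc1cc(C[C@@H]2C(=O)OC[C@H]2Cc2ccc(OC)c(OC)c2)cc(OC)c1OCc1ccccc1 | intermediate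
19 | (3S,4S)-3-{4-[2-(benzyloxy)-5-bromo-3-methoxyphenoxy]-3-methoxybenzyl}-4-(3,4-dimethoxybenzyl)dihydrofuran-2(3H)-one (lactone A closed, bromide left on ring B; formed in the flask) | COc1ccc(C[C@@H]2COC(=O)[C@H]2Cc2ccc(Oc3cc(Br)cc(OC)c3OCc3ccccc3)c(OC)c2)cc1OC | intermediate
20 | (3S,4S)-3-[4-(2-(benzyloxy)-5-{[(3S,4S)-4-(3,4-dimethoxybenzyl)-2-oxotetrahydrofuran-3-yl]methyl}-3-methoxyphenoxy)-3-methoxybenzyl]-4-(3,4-dimethoxybenzyl)dihydrofuran-2(3H)-one (O-benzyl ether of the target) | COc1ccc(C[C@@H]2COC(=O)[C@H]2Cc2ccc(Oc3cc(C[C@@H]4C(=O)OC[C@H]4Cc4ccc(OC)c(OC)c4)cc(OC)c3OCc5ccccc5)c(OC)c2)cc1OC | intermediate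
21 | (3S,4S)-4-(3,4-dimethoxybenzyl)-3-[4-(5-{[(3S,4S)-4-(3,4-dimethoxybenzyl)-2-oxotetrahydrofuran-3-yl]methyl}-2-hydroxy-3-methoxyphenoxy)-3-methoxybenzyl]dihydrofuran-2(3H)-one | COc1ccc(C[C@@H]2COC(=O)[C@H]2Cc2ccc(Oc3cc(C[C@@H]4C(=O)OC[C@H]4Cc4ccc(OC)c(OC)c4)cc(OC)c3O)c(OC)c2)cc1OC | target

**Summary**

Total step count: 9. Longest linear sequence: 6 steps (steps 1, 2, 3, 4, 8, 9).

Steps most likely to fail:

1. Step 8 (proposed new method). What may go wrong:
   - direct nickel capture of the alkoxycarbonyl radical before cyclisation, giving aryl esters;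
   - protodebromination or a stalled second coupling;
   - unproductive quenching of the photocatalyst by the electron-rich arenes;
   - attack of the C3–CH2 radical on the neighbouring dimethoxyphenyl ring.

   Fallback (known chemistry, from 17 and 8, returning at 20): 17 is coupled twice with 8 in a Heck reaction (Pd(OAc)2, P(o-tol)3, Et3N, DMF, 100 °C) to give the bis-(E)-styrenyl diol F1. Phosgene in toluene with pyridine converts it into the bis(chloroformate) F2, and benzeneselenol with pyridine then gives the bis(Se-phenyl selenocarbonate) F3. Slow addition of Bu3SnH with AIBN in benzene at 80 °C generates the two alkoxycarbonyl radicals. Each should close 5-exo-trig onto its styrene to a benzylic radical that the tin hydride reduces, and the same DBU equilibration should then deliver 20.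

2. Step 7. What may go wrong: slow C–O bond formation between two ortho-oxygenated partners, with protodeboronation and oxidative self-coupling of the boronic acid consuming 16.

   Fallback (from 15, returning at 17): 15 displaces fluoride from 1-fluoro-2-methoxy-4-nitrobenzene (K2CO3, DMF, 80 °C; SNAr activated by the para nitro group) to give the nitro diaryl ether F4. Fe/NH4Cl in EtOH/H2O reduces it to the aniline F5 without touching the C–Br bond or the benzyl ether. Diazotisation–bromination (t-BuONO, CuBr2, MeCN) then gives 17.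

3. Step 2. What may go wrong: alkylation at the γ- instead of the α-carbon of the dienolate, and base-induced reconjugation or epimerisation of the doubly activated α-centre during reaction or quench.

   Fallback (from 1 and 5, returning at 8): γ-butyrolactone is opened by sodium benzeneselenolate (PhSeSePh, NaBH4, DMF, 120 °C) to 4-(phenylselanyl)butanoic acid F6, which is coupled to 1 (DCC, DMAP, CH2Cl2) to give the saturated imide F7. Its ordinary (Z)-enolate (NaHMDS, THF, −78 °C) is benzylated by 5 on the face away from the auxiliary benzyl group to give the alkylated imide F8. LiBH4 reduction gives the selenide alcohol F9 and returns 1. Oxidation with H2O2/pyridine and syn-elimination of the selenoxide then unveils the vinyl group of 8.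

Further compounds

F1 | step 8 | bis-(E)-styrenyl diol: 17 with each Br replaced by (E)-CH=CH–CH(CH2OH)CH2(3,4-dimethoxyphenyl), (S) at both centres | OC[C@@H](Cc1ccc(OC)c(OC)c1)/C=C/c1ccc(Oc2cc(/C=C/[C@@H](CO)Cc3ccc(OC)c(OC)c3)cc(OC)c2OCc2ccccc2)c(OC)c1
F2 | step 8 | bis(chloroformate) of F1 | ClC(=O)OC[C@@H](Cc1ccc(OC)c(OC)c1)/C=C/c1ccc(Oc2cc(/C=C/[C@@H](COC(Cl)=O)Cc3ccc(OC)c(OC)c3)cc(OC)c2OCc2ccccc2)c(OC)c1
F3 | step 8 | bis(Se-phenyl selenocarbonate) of F1 | O=C([Se]c1ccccc1)OC[C@@H](Cc1ccc(OC)c(OC)c1)/C=C/c1ccc(Oc2cc(/C=C/[C@@H](COC(=O)[Se]c3ccccc3)Cc3ccc(OC)c(OC)c3)cc(OC)c2OCc2ccccc2)c(OC)c1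
F4 | step 7 | 2-(benzyloxy)-5-bromo-1-methoxy-3-(2-methoxy-4-nitrophenoxy)benzene | COc1cc([N+](=O)[O-])ccc1Oc1cc(Br)cc(OC)c1OCc1ccccc1
F5 | step 7 | 4-[2-(benzyloxy)-5-bromo-3-methoxyphenoxy]-3-methoxyaniline | COc1cc(N)ccc1Oc1cc(Br)cc(OC)c1OCc1ccccc1
F6 | step 2 | 4-(phenylselanyl)butanoic acid | OC(=O)CCC[Se]c1ccccc1
F7 | step 2 | (S)-4-benzyl-3-[4-(phenylselanyl)butanoyl]oxazolidin-2-one | O=C1OC[C@H](Cc2ccccc2)N1C(=O)CCC[Se]c1ccccc1
F8 | step 2 | (S)-4-benzyl-3-[(S)-2-(3,4-dimethoxybenzyl)-4-(phenylselanyl)butanoyl]oxazolidin-2-one | COc1ccc(C[C@@H](CC[Se]c2ccccc2)C(=O)N2C(=O)OC[C@@H]2Cc2ccccc2)cc1OC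
F9 | step 2 | (S)-2-(3,4-dimethoxybenzyl)-4-(phenylselanyl)butan-1-ol | COc1ccc(C[C@@H](CC[Se]c2ccccc2)CO)cc1OC
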